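**Assumptions.** (i) The (2S) configuration is the natural flavanone configuration. I assume (R)-t-Bu-PyOx delivers 2S; I would screen both ligand enantiomers to confirm. (ii) MOM is used as the single global phenol protecting group, removed in the last step.

## Retrosynthetic overview
1. The C2 stereocentre is set last by a Pd(II)/PyOx enantioselective 1,4-arylation of a 6-alkyl-5,7-bis(MOM)chromone with a bis-MOM catechol boronic acid. This replaces the usual chalcone and oxa-Michael route. A final global MOM removal gives the target.
2. The chromone pyranone ring is the only heterocycle formed, by DMF-DMA annulation of a 2′-hydroxyacetophenone.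
3. The regiodefined acetophenone (6-alkyl, not 8-alkyl) comes from tris-MOM-phloroglucinol by directed ortho-metalation (DoM) and Cu-catalysed allylation with (E)-7-hydroxygeranyl chloride. A second DoM/acylation and a chelation-controlled mono-MOM cleavage follow.
4. The side chain is made from geranyl acetate by a Mukaiyama hydration of the distal alkene.

## Route

**Step 1**
Reactants: 1, geranyl acetate ((2E)-3,7-dimethylocta-2,6-dien-1-yl acetate)
Product: 2, (2E)-7-hydroxy-3,7-dimethyloct-2-en-1-yl acetate
Conditions: Co(acac)2 (5 mol%), PhSiH3, O2 (balloon), i-PrOH, 0 °C → rt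
Reagents that add atoms: O2 (O=O)
Why: Mukaiyama (HAT) Markovnikov hydration. Co–H transfers H• to the more electron-rich 6,7-alkene, because the 2,3-alkene is deactivated by the allylic acetate. The tertiary radical is trapped by O2 to give the tertiary alcohol, and the E-geometry of the 2,3-alkene is untouched.

**Step 2**
Reactants: 2
Product: 3, (2E)-3,7-dimethyloct-2-ene-1,7-diol
Conditions: K2CO3, MeOH, rt
Reagents that add atoms: none
Why: Base-mediated methanolysis of the primary acetate; no stereocentre is involved and the alkene is retained.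

**Step 3**
Reactants: 3
Product: 4, (6E)-8-chloro-2,6-dimethyloct-6-en-2-ol
Conditions: MsCl, 2,4,6-collidine, LiCl, DMF, 0 °C → rt
Reagents that add atoms: LiCl ([Li+].[Cl-])
Why: Meyers allylic alcohol to chloride conversion. The primary allylic mesylate is displaced by chloride in SN2 fashion, the hindered tertiary alcohol is not activated, and the E-alkene is retained.

**Step 4**
Reactants: 5, phloroglucinol
Product: 6, 1,3,5-tris(methoxymethoxy)benzene
Conditions: MOMCl (3.6 equiv), i-Pr2NEt, CH2Cl2, 0 °C → rt
Reagents that add atoms: MOMCl (COCCl)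
Why: Standard O-alkylation of phenols to give aryl MOM ethers.

**Step 5**
Reactants: 6 (2.5 equiv), 4
Product: 7, (6E)-2,6-dimethyl-8-[2,4,6-tris(methoxymethoxy)phenyl]oct-6-en-2-ol
Conditions: n-BuLi, THF, 0 °C; then Li2CuCl4 (5 mol%), 4, −40 °C → rt
Reagents that add atoms: none
Why: The three positions of 6 are equivalent, and two flanking OMOM groups cooperatively direct lithiation between them (directed ortho-metalation). Cu(I)-catalysed SN2 allylation then gives the linear, E-retained product, with no regiochemical choice on the arene. The extra equivalents of ArLi absorb the tertiary OH proton.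

**Step 6**
Reactants: 7
Product: 8, 1-{3-[(2E)-7-hydroxy-3,7-dimethyloct-2-en-1-yl]-2,4,6-tris(methoxymethoxy)phenyl}ethan-1-one
Conditions: n-BuLi (2.6 equiv), THF, −20 → 0 °C; then AcN(OMe)Me, −78 °C → rt
Reagents that add atoms: N-methoxy-N-methylacetamide (CC(=O)N(C)OC)
Why: A second DoM occurs at the only free position, between two OMOM groups (the two free positions are equivalent), and the Weinreb amide stops at the methyl ketone stage.

**Step 7**
Reactants: 8
Product: 9, 1-[2-hydroxy-5-[(2E)-7-hydroxy-3,7-dimethyloct-2-en-1-yl]-4,6-bis(methoxymethoxy)phenyl]ethan-1-one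
Conditions: MgBr2·OEt2 (2 equiv), n-PrSH, Et2O/CH2Cl2, 0 °C → rt, stop at mono-cleavage
Reagents that add atoms: none
Why: Chelation-assisted cleavage of the ortho-acyl MOM ether.
Proposed new method: Mg2+ chelates the acetyl oxygen and an ortho-MOM oxygen, and Br−/thiol cleaves the activated oxocarbenium. The 6′-OMOM, remote from the alkyl chain, stays coplanar with the carbonyl and accessible. The 2′-OMOM, flanked by the chain, is twisted and shielded. Closest known reaction: MgBr2- or BCl3-directed selective dealkylation of the ortho-acyl ether (cf. 5-O-demethylation of chromones). This fixes the single free phenol that becomes O1, so the product is 6-alkyl and not 8-alkyl.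

**Step 8**
Reactants: 9
Product: 10, (E)-6-(7-hydroxy-3,7-dimethyloct-2-en-1-yl)-5,7-bis(methoxymethoxy)-4H-chromen-4-one
Conditions: (i) DMF-DMA (3 equiv), PhMe, 100 °C; (ii) AcOH, 50 °C
Reagents that add atoms: DMF-DMA (CN(C)C(OC)OC), which supplies the C2 carbon
Why: Enaminone formation followed by oxa-Michael addition and loss of Me2NH gives the chromone. Only one phenol is free, so the ring closure is regiodefined.

**Step 9**
Reactants: 11, 4-bromocatechol
Product: 12, 4-bromo-1,2-bis(methoxymethoxy)benzene
Conditions: MOMCl (2.5 equiv), i-Pr2NEt, CH2Cl2, 0 °C → rt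
Reagents that add atoms: MOMCl (COCCl)
Why: Standard bis-MOM protection of the catechol.

**Step 10**
Reactants: 12
Product: 13, [3,4-bis(methoxymethoxy)phenyl]boronic acid
Conditions: n-BuLi, THF, −78 °C; then B(OMe)3; aq. NH4Cl
Reagents that add atoms: B(OMe)3 (COB(OC)OC)
Why: Li–Br exchange followed by borate trapping and mild hydrolysis, which avoids MOM cleavage.

**Step 11 (key step)**
Reactants: 10, 13 (3 equiv)
Product: 14, the (2S)-tetra-MOM flavanone
Conditions: Pd(OCOCF3)2 (10 mol%), (R)-t-Bu-PyOx (12 mol%), NH4PF6, ClCH2CH2Cl, trace H2O, 60 °C, 48 h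
Reagents that add atoms: none (the aryl group comes from 13 and the added H from protonolysis)
Why: Cationic Pd(II)/PyOx catalysis: transmetalation gives Ar–Pd+, enantiofacial carbopalladation of the chromone C2=C3 bond follows, and protonolysis of the Pd-enolate sets C2 as (S) directly. This is a Pd-catalysed asymmetric conjugate arylation with an arylboronic acid.
Proposed new method: The closest known reaction is the Pd/PyOx 1,4-arylation of β-substituted cyclic enones and chromones. The extension to a very electron-rich 5,7-dialkoxy-6-alkyl chromone is the risk. Insertion into C=C is governed by Pd–carbonyl coordination rather than by enone electrophilicity, the tertiary OH and trisubstituted alkene are inert to cationic Pd–Ar, and excess boronic acid covers protodeboronation.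

**Step 12**
Reactants: 14
Product: 15, prokinawan, (2S)-2-(3,4-dihydroxyphenyl)-5,7-dihydroxy-6-[(2E)-7-hydroxy-3,7-dimethyloct-2-en-1-yl]chroman-4-one
Conditions: 1.25 M HCl in MeOH, 40 °C, degassed
Reagents that add atoms: none
Why: Acidolysis of the four aryl MOM acetals. Flavanone C2 epimerisation needs base-type ring-opening, which is absent, and dilute HCl at 40 °C is mild enough for the tertiary alcohol and the E-alkene.

## Compound list
1 | geranyl acetate | CC(C)=CCC/C(C)=C/COC(C)=O | starting material
2 | (2E)-7-hydroxy-3,7-dimethyloct-2-en-1-yl acetate | CC(=O)OC/C=C(\C)CCCC(C)(C)O | intermediate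
3 | (2E)-3,7-dimethyloct-2-ene-1,7-diol | OC/C=C(\C)CCCC(C)(C)O | intermediate
4 | (6E)-8-chloro-2,6-dimethyloct-6-en-2-ol | ClC/C=C(\C)CCCC(C)(C)O | intermediate
5 | phloroglucinol | Oc1cc(O)cc(O)c1 | starting material
6 | 1,3,5-tris(methoxymethoxy)benzene | COCOc1cc(OCOC)cc(OCOC)c1 | intermediate
7 | (6E)-2,6-dimethyl-8-[2,4,6-tris(MOMO)phenyl]oct-6-en-2-ol | COCOc1cc(OCOC)c(C/C=C(\C)CCCC(C)(C)O)c(OCOC)c1 | intermediate
8 | aryl methyl ketone, tris-MOM, chain-bearing | CC(=O)c1c(OCOC)c(C/C=C(\C)CCCC(C)(C)O)c(OCOC)cc1OCOC | intermediate
9 | 2′-hydroxy-4′,6′-bis(MOMO)-5′-chain acetophenone | CC(=O)c1c(OCOC)c(C/C=C(\C)CCCC(C)(C)O)c(OCOC)cc1O | intermediate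
10 | 6-chain-5,7-bis(MOMO)chromone | O=c1ccoc2cc(OCOC)c(C/C=C(\C)CCCC(C)(C)O)c(OCOC)c12 | intermediate
11 | 4-bromocatechol | Oc1ccc(Br)cc1O | starting material
12 | 4-bromo-1,2-bis(MOMO)benzene | COCOc1ccc(Br)cc1OCOC | intermediate
13 | 3,4-bis(MOMO)phenylboronic acid | COCOc1ccc(B(O)O)cc1OCOC | intermediate
14 | (2S)-tetra-MOM flavanone | C/C(=C\Cc1c(OCOC)cc2c(c1OCOC)C(=O)C[C@@H](c1ccc(OCOC)c(OCOC)c1)O2)CCCC(C)(C)O | intermediate
15 | prokinawan | C/C(=C\Cc1c(O)cc2c(c1O)C(=O)C[C@@H](c1ccc(O)c(O)c1)O2)CCCC(C)(C)O | target

**Step count:** 12 steps in total, with 9 in the longest linear sequence (1 → 2 → 3 → 4 → 7 → 8 → 9 → 10 → 14 → 15, i.e. steps 1, 2, 3, 5, 6, 7, 8, 11, 12).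

**Three steps most likely to fail**
1. **Step 11 (Pd-catalysed asymmetric arylation of the electron-rich chromone).** Reactivity or ee may be poor.
   - Fallback: Claisen–Schmidt condensation of 9 with 3,4-bis(MOMO)benzaldehyde, then bifunctional-catalyst (cinchona-thiourea or chiral phosphoric acid) asymmetric intramolecular oxa-Michael cyclisation of the 2′-hydroxychalcone, converging on 14.
2. **Step 7 (regioselective mono-MOM cleavage).** It may give a mixture of 6-alkyl and 8-alkyl precursors.
   - Fallback: start from 1,3-bis(MOMO)benzene, then DoM/allylation, Ir-catalysed C5–H borylation and oxidation to 4-alkyl-3,5-bis(MOMO)phenol, then Casnati ortho-formylation, MeMgBr addition and oxidation to reach 9 with fixed regiochemistry.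
3. **Step 1 (chemoselective Mukaiyama hydration of the 6,7-alkene).** It may over-reduce or hydrate the wrong alkene.
   - Fallback: NBS, THF/H2O on geranyl acetate to give the terminal bromohydrin, then K2CO3/MeOH to give 6,7-epoxygeraniol, then LiEt3BH opening at the less hindered carbon to give diol 3 directly.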